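**Plan**
- Retrosynthetic cuts: first the C(sp)–C(sp2) bond of the enyne (Sonogashira). Then the ring bond O2–C3 of the 1,2-dioxane together with the carboxyl C1–O bond, which folds the β-peroxy acid back into a β-lactone bearing a hydroperoxy ketal. Then the O–O/OMe unit on C6 back to a methylidene group (ozonolysis in MeOH), the lactone C(=O)–CH2 bond back to CO plus a terminal epoxide, and the two allylic C–C bonds back to 3-chloro-2-(chloromethyl)propene.
- Enabling feature: ring carbon C3 carries O2 and, two atoms away, the carboxyl carbon, which is an opened oxetan-2-one. The OOH on C6 reaches C3 through a six-membered (6-exo-tet) transition state. C6 is a peroxyketal carbon (O1 and OMe on one carbon) and can be epimerised by acid.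
- Forward order: chain assembly on the methallyl linchpin, epoxide, β-lactone (temporary strained ring), hydroperoxy ketal, then the 1,2-dioxane (the only ring of the target, closed last), then the side-chain coupling.
- Stereochemistry: C3 comes from (R)-epichlorohydrin (retention through epoxide and lactone, one inversion in the ring closure, R to S). C6 comes from thermodynamic (anomeric) equilibration in the same flask. The E-alkene comes from a Takai olefination.

Key step: step 6

Remark: ring locants used here are O1, O2, C3 (CH bearing CH2CO2H), C4, C5, C6 (ketal carbon). The target is then (3S,6R) with OMe cis to the CH2CO2H arm, and it is assumed that this epimer (axial OMe, both carbon substituents equatorial) is the thermodynamically preferred one.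

**Step 1**
Reactants: 1 (4-bromobut-1-yn-1-yl)trimethylsilane; 2 3-chloro-2-(chloromethyl)prop-1-ene
Product: 4 [6-(chloromethyl)hept-6-en-1-yn-1-yl]trimethylsilane, via Grignard reagent 3 (not isolated)
Conditions: Mg, THF, 40 °C; then slow addition to 2 (3 equiv), Li2CuCl4 (3 mol %), THF, −20 → 0 °C
Reagents that add atoms: none
Why: Copper-catalysed Grignard–allylic chloride coupling; the dichloride is symmetrical, so SN2 and SN2' attack give the same product, and its excess with slow inverse addition should suppress double substitution (no stereocentre).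

**Step 2**
Reactants: 4 [6-(chloromethyl)hept-6-en-1-yn-1-yl]trimethylsilane; 5 (R)-epichlorohydrin
Product: 7 (2R)-1-chloro-5-methylidene-10-(trimethylsilyl)dec-9-yn-2-ol, via allylmagnesium chloride 6 (not isolated)
Conditions: Mg (excess, activated), THF, 0 °C, slow addition of 4; then 5, CuI (5 mol %), −40 → −10 °C; aq NH4Cl
Reagents that add atoms: none
Why: Copper-catalysed Grignard opening of a terminal epoxide; the 2-substituted allyl reagent (both allyl termini equivalent) should attack the unsubstituted oxirane carbon faster than the C–Cl carbon, so the stereocentre of 5 is carried over untouched.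

**Step 3**
Reactants: 7 (2R)-1-chloro-5-methylidene-10-(trimethylsilyl)dec-9-yn-2-ol
Product: 9 (2R)-2-(3-methylideneoct-7-yn-1-yl)oxirane, via silyl epoxide 8 (not isolated)
Conditions: K2CO3 (3 equiv), MeOH, 0 °C → rt
Reagents that add atoms: none
Why: Intramolecular Williamson etherification of the chlorohydrin closes the epoxide with the C–O bond of the stereocentre retained, and the same methanolic carbonate should protodesilylate the alkynylsilane.

**Step 4**
Reactants: 9 (2R)-2-(3-methylideneoct-7-yn-1-yl)oxirane
Product: 10 (4R)-4-(3-methylideneoct-7-yn-1-yl)oxetan-2-one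
Conditions: [(salph)Al(THF)2][Co(CO)4] (2 mol %), CO (60 bar), DME, 50 °C
Reagents that add atoms: carbon monoxide, [C-]#[O+]
Why: Ring-expanding epoxide carbonylation with a Lewis acid/cobaltate ion pair; [Co(CO)4]− opens the activated epoxide at the unsubstituted carbon, and CO insertion and acyl–O closure give the β-lactone with the C–O stereocentre retained (R), the 18-electron cobaltate not being expected to engage the alkene or alkyne.

**Step 5**
Reactants: 10 (4R)-4-(3-methylideneoct-7-yn-1-yl)oxetan-2-one
Product: 12 (4R)-4-(3-hydroperoxy-3-methoxyoct-7-yn-1-yl)oxetan-2-one (both epimers at the ketal carbon), via carbonyl oxide 11 (not isolated)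
Conditions: O3 (1.0 equiv, Sudan Red 7B end point), CH2Cl2/MeOH 4:1, −78 °C; N2 purge; no reductive work-up
Reagents that add atoms: ozone, [O-][O+]=O; methanol, CO
Why: Ozonolysis by the Criegee mechanism with solvent trapping; the 1,1-disubstituted alkene should react far faster than the terminal alkyne, the primary ozonide fragments to formaldehyde and the ketone O-oxide, and methanol captures the latter as the α-methoxy hydroperoxide, the new ketal carbon forming without facial control (corrected in step 6).

**Step 6**
Reactants: 12 (4R)-4-(3-hydroperoxy-3-methoxyoct-7-yn-1-yl)oxetan-2-one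
Product: 14 2-[(3S,6R)-6-methoxy-6-(pent-4-yn-1-yl)-1,2-dioxan-3-yl]acetic acid, via C6-epimeric potassium carboxylate 13 (not isolated)
Conditions: KOtBu (1.05 equiv), 18-crown-6 (1.1 equiv), THF (0.01 M), −40 → 0 °C; then CSA (1.3 equiv), MeOH (10 equiv), 0 °C → rt
Reagents that add atoms: methanol, CO (exchanges into the ketal OMe during the equilibration)
Why: Proposed new method: deprotonation of the hydroperoxy ketal (pKa about 12.5) gives a peroxy anion that should attack C4 of the oxetan-2-one from the face opposite the ring oxygen in an intramolecular SN2 reaction (alkyl–oxygen cleavage), so that release of the four-ring strain expels the carboxylate and the O2–C3 bond and the free CH2CO2− arm of the target arise in one event. The closest known reaction types are the base-mediated (KOtBu/18-crown-6) intramolecular alkylation of hydroperoxy acetals by secondary mesylates to 3-alkoxy-1,2-dioxanes and the SN2 opening of 4-alkyl-β-lactones at C4 by carboxylate, azide, thiolate or a tethered carbonyl oxygen, all with inversion; a hydroperoxide has not been used as the nucleophile toward a β-lactone. The 1,2-dioxane closes in the 6-exo-tet mode. C3 is set by this inversion of the (R)-lactone carbon, which traces back to (R)-epichlorohydrin, and becomes (S); C6 enters as a mixture and is then funnelled, by acid-catalysed loss and re-addition of methanol through the cyclic peroxycarbenium ion, into the thermodynamic epimer with an axial (anomeric) OMe and both carbon substituents equatorial, which is the (3S,6R) arrangement. The selectivity needed is attack at the alkyl carbon and not at the acyl carbon: the tether secures it, since acyl attack would need a bridged eight-membered transition state, while high dilution holds back intermolecular perhydrolysis and the weakly basic peroxy anion cannot enolise the lactone or deprotonate the alkyne.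

**Step 7**
Reactants: 15 dec-9-en-1-ol
Product: 16 dec-9-enal
Conditions: Dess–Martin periodinane (1.1 equiv), CH2Cl2, rt
Reagents that add atoms: none
Why: Dess–Martin oxidation of a primary alcohol stops at the aldehyde and leaves the terminal alkene untouched.

**Step 8**
Reactants: 16 dec-9-enal
Product: 17 (1E)-1-iodoundeca-1,10-diene
Conditions: CrCl2 (6 equiv), CHI3 (2 equiv), THF/1,4-dioxane 1:6, 0 °C → rt
Reagents that add atoms: iodoform, IC(I)I
Why: Takai olefination; the gem-dichromium species from iodoform adds to the aldehyde and elimination from the β-oxidochromium intermediate should give the (E)-vinyl iodide, the dioxane co-solvent raising the E preference and the terminal alkene being inert.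

**Step 9**
Reactants: 14 2-[(3S,6R)-6-methoxy-6-(pent-4-yn-1-yl)-1,2-dioxan-3-yl]acetic acid; 17 (1E)-1-iodoundeca-1,10-diene
Product: 18 2-[(3S,6R)-6-[(6E)-hexadeca-6,15-dien-4-yn-1-yl]-6-methoxy-1,2-dioxan-3-yl]acetic acid
Conditions: PdCl2(PPh3)2 (3 mol %), CuI (5 mol %), Et3N (5 equiv), THF (degassed), rt; pH 5 buffer work-up
Reagents that add atoms: none
Why: Sonogashira coupling; oxidative addition to the vinyl iodide and reductive elimination proceed with retention of the E geometry, the carboxylic acid is carried as its ammonium salt, and the dialkyl peroxyketal should survive the mild, base-buffered conditions at room temperature.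

**Compound list**
1 | (4-bromobut-1-yn-1-yl)trimethylsilane | C[Si](C)(C)C#CCCBr | starting material
2 | 3-chloro-2-(chloromethyl)prop-1-ene | C=C(CCl)CCl | starting material
3 | [4-(trimethylsilyl)but-3-yn-1-yl]magnesium bromide | C[Si](C)(C)C#CCC[Mg]Br | intermediate
4 | [6-(chloromethyl)hept-6-en-1-yn-1-yl]trimethylsilane | C=C(CCl)CCCC#C[Si](C)(C)C | intermediate
5 | (R)-epichlorohydrin, (2R)-2-(chloromethyl)oxirane | ClC[C@H]1CO1 | starting material
6 | [2-methylidene-7-(trimethylsilyl)hept-6-yn-1-yl]magnesium chloride | C=C(C[Mg]Cl)CCCC#C[Si](C)(C)C | intermediate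
7 | (2R)-1-chloro-5-methylidene-10-(trimethylsilyl)dec-9-yn-2-ol | C[Si](C)(C)C#CCCCC(=C)CC[C@@H](O)CCl | intermediate
8 | trimethyl{6-methylidene-8-[(2R)-oxiran-2-yl]oct-1-yn-1-yl}silane | C[Si](C)(C)C#CCCCC(=C)CC[C@@H]1CO1 | intermediate
9 | (2R)-2-(3-methylideneoct-7-yn-1-yl)oxirane | C#CCCCC(=C)CC[C@@H]1CO1 | intermediate
10 | (4R)-4-(3-methylideneoct-7-yn-1-yl)oxetan-2-one | C#CCCCC(=C)CC[C@@H]1CC(=O)O1 | intermediate
11 | carbonyl oxide (ketone O-oxide) derived from 10 | C#CCCCC(=[O+][O-])CC[C@@H]1CC(=O)O1 | intermediate
12 | (4R)-4-(3-hydroperoxy-3-methoxyoct-7-yn-1-yl)oxetan-2-one, both epimers at the ketal carbon | C#CCCCC(OC)(OO)CC[C@@H]1CC(=O)O1 | intermediate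
13 | potassium 2-[(3S)-6-methoxy-6-(pent-4-yn-1-yl)-1,2-dioxan-3-yl]acetate, both C6 epimers | C#CCCCC1(OC)CC[C@@H](CC(=O)[O-])OO1.[K+] | intermediate
14 | 2-[(3S,6R)-6-methoxy-6-(pent-4-yn-1-yl)-1,2-dioxan-3-yl]acetic acid | C#CCCC[C@]1(OC)CC[C@@H](CC(=O)O)OO1 | intermediate
15 | dec-9-en-1-ol | C=CCCCCCCCCO | starting material
16 | dec-9-enal | C=CCCCCCCCC=O | intermediate
17 | (1E)-1-iodoundeca-1,10-diene | C=CCCCCCCC/C=C/I | intermediate
18 | 2-[(3S,6R)-6-[(6E)-hexadeca-6,15-dien-4-yn-1-yl]-6-methoxy-1,2-dioxan-3-yl]acetic acid | C=CCCCCCCC/C=C/C#CCCC[C@]1(OC)CC[C@@H](CC(=O)O)OO1 | target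

**Step count**
Total steps: 9. Longest linear sequence: 7 (steps 1 to 6, then step 9).

**Steps most likely to fail**

Step 6. The peroxy anion may attack the lactone carbonyl of a second molecule (perhydrolysis and oligomerisation), or base-induced elimination may outrun the 6-exo-tet closure; the acid equilibration may also funnel C6 incompletely. The fallback uses known chemistry, sets out from 9 and comes back at 14. Ring expansion of the epoxide with dimethylsulfoxonium methylide (Me3S(O)I, KOtBu, tBuOH, 50 °C, Corey–Chaykovsky type, retention at the C–O carbon) should give (2R)-2-(3-methylideneoct-7-yn-1-yl)oxetane F1. Ozonolysis in CH2Cl2/MeOH as in step 5 should give (2R)-2-(3-hydroperoxy-3-methoxyoct-7-yn-1-yl)oxetane F2. The known Lewis-acid-mediated intramolecular opening of an oxetane by a tethered hydroperoxide (TMSOTf cat., CH2Cl2, −40 → 0 °C, 6-exo, inversion), followed by the same MeOH/CSA equilibration, should give 2-[(3S,6R)-6-methoxy-6-(pent-4-yn-1-yl)-1,2-dioxan-3-yl]ethan-1-ol F3. Oxidation of the primary alcohol (TEMPO cat., PhI(OAc)2, MeCN/pH 7 buffer) should then give 14.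

Step 4. The terminal alkyne may deactivate the cobalt catalyst (hydrocobaltation or alkyne complex formation), or a second carbonylation may lead on to the succinic anhydride. The fallback sets out from 9 and comes back at 10. Periodic acid cleavage of the terminal epoxide (H5IO6, THF/H2O, 0 °C) should give 4-methylidenenon-8-ynal F4. The cinchona alkaloid/LiClO4-catalysed acyl halide–aldehyde cyclocondensation (AcCl, iPr2NEt, O-trimethylsilylquinine or O-trimethylsilylquinidine, the pseudoenantiomer being chosen for the R lactone, CH2Cl2/Et2O, −78 °C) should then give 10. The stereocentre would then come from the catalyst instead of the chiral pool.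

Step 9. Copper(I) or phosphine may cleave the O–O bond reductively, or alkyne homocoupling may compete with the cross-coupling of the carboxylate-bearing alkyne. The fallback reverses the polarity of the coupling, sets out from 14 and 17 and comes back at 18. Bromination of the alkyne C–H (NBS, AgNO3 cat., acetone, rt) should give 2-[(3S,6R)-6-(5-bromopent-4-yn-1-yl)-6-methoxy-1,2-dioxan-3-yl]acetic acid F5. Iodine–lithium exchange on 17 (tBuLi, Et2O, −78 °C) and quenching with Bu3SnCl should give tributyl[(1E)-undeca-1,10-dien-1-yl]stannane F6. A copper-free and amine-free Stille coupling of the two (Pd2(dba)3, AsPh3, THF, rt) should give 18 with retention of the E geometry.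

**Further compounds**
F1 | step 6 | (2R)-2-(3-methylideneoct-7-yn-1-yl)oxetane | C#CCCCC(=C)CC[C@@H]1CCO1
F2 | step 6 | (2R)-2-(3-hydroperoxy-3-methoxyoct-7-yn-1-yl)oxetane, both epimers at the ketal carbon | C#CCCCC(OC)(OO)CC[C@@H]1CCO1
F3 | step 6 | 2-[(3S,6R)-6-methoxy-6-(pent-4-yn-1-yl)-1,2-dioxan-3-yl]ethan-1-ol | C#CCCC[C@]1(OC)CC[C@@H](CCO)OO1
F4 | step 4 | 4-methylidenenon-8-ynal | C#CCCCC(=C)CCC=O
F5 | step 9 | 2-[(3S,6R)-6-(5-bromopent-4-yn-1-yl)-6-methoxy-1,2-dioxan-3-yl]acetic acid | BrC#CCCC[C@]1(OC)CC[C@@H](CC(=O)O)OO1
F6 | step 9 | tributyl[(1E)-undeca-1,10-dien-1-yl]stannane | C=CCCCCCCC/C=C/[Sn](CCCC)(CCCC)CCCC
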